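Remark: α and β refer to the usual eudesmane drawing with the C10 methyl group β. Read this way the target is 1β-arylmethyl, 4α-OH, 5α-H, 7β-isopropenyl, 10β-CH3.
Remark: the facial sense of the amine catalyst in step 2 is assumed to be that of its known enamine additions (electrophile on the face remote from the diarylmethyl arm). If it is the opposite, the mirror-image catalyst is used.

## The problem

Compound 29 is a eudesmane sesquiterpene whose C1 carries, through one methylene group, a hexasubstituted phloroglucinol bearing a formyl and an isobutyryl group. Eudesmane numbering is used throughout: ring A is C1–C5 and C10, ring B is C5–C10; C4 bears OH and CH3, C7 the isopropenyl group, C10 the angular CH3. The decalin is trans-fused with five stereocentres (C1, C4, C5, C7, C10). C1, C10 and C5 are contiguous and C10 is quaternary, with two carbon arms (CH3 and C9) so similar in size that neither C1 nor C5 can be set against C10 by thermodynamics alone. Once the trans-decalin stands, it controls the rest: the axial C10 methyl group closes the β face of ring A, which is what a 4α-hydroxyl group needs, and a chair ring B puts the C7 side chain equatorial. C5 cannot be corrected after ring closure, so it must be right on the monocyclic stage. Three groups are fragile: the isopropenyl group (an unhindered 1,1-disubstituted alkene that competes in hydroboration, hydrogenation and electrophilic additions and isomerises next to a carbonyl group or with acid), the tertiary C4 alcohol (ionises and eliminates with acid), and the acylated phloroglucinol (chelating, oxidisable), which is best completed last. The handle for the key step is the isopropenyl group on C7 next to C6 in ring B: it is the pattern left when a prenyl-terminated chain C9–C8–C7=C11 on C10 closes onto a C6 aldehyde on C5 in a carbonyl-ene reaction, as citronellal gives isopulegol.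

## Retrosynthesis

**29 ⇒ 28 ⇒ 27 ⇒ 25 ⇒ 22 (arene last).** The three phenol O–CH3 bonds, the aryl–CHO bond and the aryl–acyl bond are cut first. In 22 the arene is a 2-alkyl-1,3,5-trimethoxybenzene whose two free positions are equivalent and each flanked by two methoxy groups, so two directed metalations (with 23, then with a formamide) and one oxidation build the substitution pattern. Methyl ethers are chosen because they must survive Lewis acids, organometallics, a tin radical step, peracid and hydride on the way; the price is a thiolate demethylation at the end. Attaching a finished acylphloroglucinol to a C1 carbonyl on the decalin was set aside: it would need hydroboration or acidic benzylic reduction in the presence of the isopropenyl group.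

**22 ⇒ 21 ⇒ 20 (C4–O).** A methyl nucleophile on a C4 ketone would come from the α face and give the wrong 4β-alcohol, so the oxygen must be delivered to an alkene from the α face. A trisubstituted C3=C4 alkene is chosen over an exocyclic one because peracid then tells it apart from the isopropenyl group. The forward steps must give the α-epoxide 21 and open it with hydride at C3 only.

**20 ⇒ 19 ⇒ 18 (C6–H).** The ene reaction leaves a hydroxyl group on C6 that the target lacks; it is removed through a thionocarbonate radical reduction. Oxidising C6 and using the ketone for further chemistry was rejected: a C6 ketone has the isopropenyl-bearing C7 as one α-carbon and would invite conjugation and loss of regiocontrol.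

**18 ⇒ 17 (key step, C6–C7).** Cutting C6–C7 with return of one hydrogen from O6 to a C11 methyl group opens ring B to aldehyde 17. This removes one ring and two stereocentres (C6, C7) and reduces the problem to a cyclohexene with three contiguous stereocentres. Forward, the chair transition state must place the new groups equatorial. Three choices of what 17 carries beside the reacting groups shape everything before it:
- The arylmethyl group is already on C1. It is inert in the ene step, it spares all C1 chemistry after the isopropenyl group exists, and as a C1 substituent trans to the chain it gives C5 a thermodynamic preference; a C1 substituent cis to the chain would give none.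
- C4 already carries its methyl group as a C3=C4 alkene, so that no enolate chemistry is needed after ring closure.
- C6 is the only oxygen to be removed later.

**17 ⇒ 16 ⇒ 15 ⇒ 13 (C4–CH3, aldehyde unmasking).** The β,γ-unsaturated aldehyde is stored as its dimethyl acetal 16, and the C4–CH3 bond is cut back to enol triflate 15 and ketone 13. Forward, enolisation of 13 must go towards C3, which is expected because C5 is a shielded methine between C10 and the acetal.

**13 ⇒ 11 ⇒ 8 + 10 (from 9) (C5–C6 and C10–C9).** The C5–C6 bond is cut to a silyl enol ether and a one-carbon electrophile at the orthoester level, and the C10–C9 bond to enone 8 and Grignard reagent 10. This removes the quaternary centre and C5 together and leaves a cyclohexenone with one stereocentre. Forward, the chain must enter anti to the C1 arylmethyl group, and C5 must then be equilibrated next to the ketone.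

**8 ⇒ 7 ⇒ 6 ⇒ 5 ⇒ 3 + 4 (ring A and C1).** The C10 methyl group is removed (conjugate addition then dehydrogenation in the forward sense), the enone is opened at C5=C10 by a retro-aldol condensation, and the C1–C2 bond of 5 is cut to aldehyde 3 and enone 4. The enamine-catalysed Michael addition sets C1, the one stereocentre from which all others are relayed. A C10-first entry by enantioselective reduction of a 2,2-disubstituted cyclohexane-1,3-dione was weighed against this: it fixes C10 well but leaves a C1 oxygen cis to the chain and no handle at C4.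

**3 ⇒ 1 + 2 (aryl–CH2).** The aryl–carbon bond is cut to iodide 1 and allylic alcohol 2; a Heck arylation gives the three-carbon aldehyde directly.

## Roads not taken

**Alternative 1:** The cut is the C4=C5 bond of a ring A enone. Forward, an amino acid such as proline would condense the ethyl ketone arm of triketone A2 through C4 onto one of the two ring B carbonyl groups, giving enedione ester A1 and fixing C10 and C7. Merits: ring A, the quaternary centre and the C4 methyl group arrive in one catalytic step, the arylmethyl group is present from the start, and the C7 ester is a precursor of the isopropenyl group. Weak points here: A2 already contains the C1 stereocentre, so the catalyst must choose between the carbonyl groups in a matched or mismatched sense. Ethyl ketones react through a more hindered enamine than methyl ketones. A1 carries oxygen at C3 and C9 that the target lacks, C4=C5 must still become 4α-OH/5α-H, and the ester must become the alkene regioselectively. Comparison: it reaches a bicyclic intermediate sooner and sets C10 by catalysis, where the chosen plan relays C10 from C1. Against that, the chosen plan has a single oxygen to remove after ring closure, and it obtains C7 and the isopropenyl group in the ring-forming step.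

**Alternative 2:** The aromatic ring itself is cut, between the carbons that become the acyl-bearing carbon and its hydroxylated neighbour. Forward, Mg(OMe)2 would deprotonate triketo ester A4 at the methylene between the two far carbonyl groups; Claisen condensation onto the ester and enolisation would give the deformyl acylphloroglucinol A3, and a formylation would finish. Merits: no phenol protecting groups, no aryl–metal chemistry, the acyl group is built in, and the end game is two steps. Weak points: it solves only the arene, so the complete terpene with all five stereocentres must exist first. A 3,5,7-triketo ester can also close by aldol reaction or O-acylation. The final electrophilic formylation exposes the isopropenyl group and the tertiary alcohol to acid. Comparison: its end game is better than the chosen one, which pays four late steps including a thiolate demethylation. The chosen plan sets against this an arene that is a robust spectator from step 1 and also serves as the large C1 substituent that directs C10 and C5.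

**Alternative 3:** The cuts are C10–CH3 and C4–C5. Forward, AlMe3 with a chiral phosphoramidite complex of copper thiophene-2-carboxylate would add methyl to C10 of dienone A6, and the aluminium enolate would close ring A by aldol addition of C5 to the tethered methyl ketone, giving hydroxy ketone A5. Merits: C10, C5 and the C4 carbinol are set in one operation, C10 by a catalyst, and the arylidene is already at C1. Weak points: in A6, 1,6-addition at the arylidene carbon competes with 1,4-addition at the disubstituted C10. The aldol must give the trans fusion and the 4α-alcohol at once, and A5 can revert. Afterwards the arylidene must be reduced to the 1β-arylmethyl group and the isopropenyl group installed next to the C6 ketone, which means enolate chemistry at C7. Comparison: for C4 and for step count to the decalin this road is better; the chosen plan spends four steps (triflate, methylation, epoxidation, hydride) on the C4 carbinol. The chosen plan sets against this that ring B, C7 and the isopropenyl group come from one well-precedented step, and that no carbonyl group is ever next to C7.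

Key step: step 11

## Route

Step 1
Reactants: 1 2-iodo-1,3,5-trimethoxybenzene; 2 prop-2-en-1-ol
Product: 3 3-(2,4,6-trimethoxyphenyl)propanal
Conditions: Pd(OAc)2 (5 mol%), Bu4NCl, NaHCO3, DMF, 50 °C
Reagents that add atoms: none
Why: Heck arylation of an allylic alcohol under Jeffery conditions: the aryl group adds to the terminal carbon and β-hydride elimination towards the carbinol gives the enol and hence the saturated aldehyde; the methyl ethers are inert.

Step 2
Reactants: 3 3-(2,4,6-trimethoxyphenyl)propanal; 4 but-3-en-2-one
Product: 5 (S)-5-oxo-2-(2,4,6-trimethoxybenzyl)hexanal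
Conditions: (S)-2-[methoxy(diphenyl)methyl]pyrrolidine (5 mol%), ethyl 3,4-dihydroxybenzoate (20 mol%), neat, 4 °C
Reagents that add atoms: none
Why: Enamine-catalysed Michael addition of an aldehyde to methyl vinyl ketone; the diphenyl(methoxy)methyl arm shields one face of the E-enamine, so the enone enters from the open face and sets C1, from which all other stereocentres are relayed.

Step 3
Reactants: 5 (S)-5-oxo-2-(2,4,6-trimethoxybenzyl)hexanal
Product: 6 (S)-4-(2,4,6-trimethoxybenzyl)cyclohex-2-en-1-one
Conditions: LiOH, i-PrOH, 20 °C
Reagents that add atoms: none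
Why: Intramolecular aldol condensation of the methyl ketone enolate onto the aldehyde, the only six-membered mode, closes ring A; the mild base is chosen so that ring closure outruns epimerisation of the α-branched aldehyde.

Step 4
Reactants: 6 (S)-4-(2,4,6-trimethoxybenzyl)cyclohex-2-en-1-one
Product: 7 trimethyl{[(3S,4S)-3-methyl-4-(2,4,6-trimethoxybenzyl)cyclohex-1-en-1-yl]oxy}silane (3,4-trans)
Conditions: MeMgBr, CuBr·SMe2 (10 mol%), Me3SiCl, THF, −78 °C
Reagents that add atoms: methylmagnesium bromide, C[Mg]Br; chlorotrimethylsilane, C[Si](C)(C)Cl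
Why: Copper-catalysed conjugate addition with silyl trapping of the enolate puts the future C10 methyl group in place; the new centre becomes trigonal again in step 5, so its configuration does not matter.

Step 5
Reactants: 7 trimethyl{[(3S,4S)-3-methyl-4-(2,4,6-trimethoxybenzyl)cyclohex-1-en-1-yl]oxy}silane
Product: 8 (S)-3-methyl-4-(2,4,6-trimethoxybenzyl)cyclohex-2-en-1-one
Conditions: Pd(OAc)2 (1.05 equiv), MeCN, 20 °C
Reagents that add atoms: none
Why: Saegusa–Ito oxidation: the palladium enolate loses the C10 hydrogen by β-hydride elimination and returns the enone, now methylated at C10; no base is present, so C1 is untouched.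

Step 6
Reactants: 8 (S)-3-methyl-4-(2,4,6-trimethoxybenzyl)cyclohex-2-en-1-one; 9 5-bromo-2-methylpent-2-ene
Product: 11 trimethyl{[(3S,4S)-3-methyl-3-(4-methylpent-3-en-1-yl)-4-(2,4,6-trimethoxybenzyl)cyclohex-1-en-1-yl]oxy}silane, via Grignard reagent 10 (not isolated)
Conditions: 9, Mg, THF; then 8, CuBr·SMe2 (20 mol%), Me3SiCl, HMPA, THF, −78 °C → −40 °C
Reagents that add atoms: chlorotrimethylsilane, C[Si](C)(C)Cl
Why: Me3SiCl-accelerated copper-catalysed conjugate addition to a β,β-disubstituted enone, as with 3,4-dialkylcyclohexenones: the chain enters C10 anti to the pseudoaxial C1 arylmethyl group, so the chain is trans and the methyl group cis to CH2Ar. The enolate is kept as the silyl enol ether for step 7.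

Step 7
Reactants: 11 trimethyl{[(3S,4S)-3-methyl-3-(4-methylpent-3-en-1-yl)-4-(2,4,6-trimethoxybenzyl)cyclohex-1-en-1-yl]oxy}silane
Product: 13 (2S,3S,4S)-2-(dimethoxymethyl)-3-methyl-3-(4-methylpent-3-en-1-yl)-4-(2,4,6-trimethoxybenzyl)cyclohexan-1-one, via 5-epimeric keto acetal 12 (not isolated)
Conditions: HC(OMe)3, Me3SiOTf (10 mol%), CH2Cl2, −78 °C; then K2CO3, MeOH, 20 °C
Reagents that add atoms: trimethyl orthoformate, COC(OC)OC
Why: Mukaiyama-type addition of the silyl enol ether to the dimethoxycarbenium ion brings in C6 at the aldehyde oxidation level. C5, α to the C4 ketone, is then equilibrated to the epimer with the acetal trans to the chain, the only one in which CH2Ar, chain and acetal are all equatorial with just the C10 methyl group axial.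

Step 8
Reactants: 13 (2S,3S,4S)-2-(dimethoxymethyl)-3-methyl-3-(4-methylpent-3-en-1-yl)-4-(2,4,6-trimethoxybenzyl)cyclohexan-1-one
Product: 15 (4S,5S,6R)-6-(dimethoxymethyl)-5-methyl-5-(4-methylpent-3-en-1-yl)-4-(2,4,6-trimethoxybenzyl)cyclohex-1-en-1-yl trifluoromethanesulfonate, via potassium enolate 14 (not isolated)
Conditions: KN(SiMe3)2, THF, −78 °C; then PhNTf2
Reagents that add atoms: N-phenylbis(trifluoromethanesulfonimide), O=S(=O)(N(c1ccccc1)S(=O)(=O)C(F)(F)F)C(F)(F)F
Why: Kinetic deprotonation takes a C3 hydrogen, because C5 is a shielded methine between the quaternary C10 and the acetal; O-sulfonylation fixes the C3=C4 enol triflate without touching C5.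

Step 9
Reactants: 15 (4S,5S,6R)-6-(dimethoxymethyl)-5-methyl-5-(4-methylpent-3-en-1-yl)-4-(2,4,6-trimethoxybenzyl)cyclohex-1-en-1-yl trifluoromethanesulfonate
Product: 16 (3S,4S,5S)-3-(dimethoxymethyl)-2,4-dimethyl-4-(4-methylpent-3-en-1-yl)-5-(2,4,6-trimethoxybenzyl)cyclohex-1-ene
Conditions: MeMgBr, Fe(acac)3 (5 mol%), THF/NMP, −30 °C → 0 °C
Reagents that add atoms: methylmagnesium bromide, C[Mg]Br
Why: Iron-catalysed cross-coupling of an alkenyl triflate with a Grignard reagent puts the C15 methyl group on C4 and leaves the trisubstituted C3=C4 alkene needed for the C4 carbinol; acetal and aryl ethers are inert.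

Step 10
Reactants: 16 (3S,4S,5S)-3-(dimethoxymethyl)-2,4-dimethyl-4-(4-methylpent-3-en-1-yl)-5-(2,4,6-trimethoxybenzyl)cyclohex-1-ene
Product: 17 (1S,5S,6S)-2,6-dimethyl-6-(4-methylpent-3-en-1-yl)-5-(2,4,6-trimethoxybenzyl)cyclohex-2-ene-1-carbaldehyde
Conditions: 10% aq. oxalic acid on SiO2, CH2Cl2, 20 °C
Reagents that add atoms: water, O
Why: Mild hydrolysis of a dimethyl acetal on wet acidic silica; the weak acid and short contact are chosen so that the β,γ-unsaturated aldehyde is not conjugated and C5 is kept. Aldehyde 17 is used at once.

Step 11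
Reactants: 17 (1S,5S,6S)-2,6-dimethyl-6-(4-methylpent-3-en-1-yl)-5-(2,4,6-trimethoxybenzyl)cyclohex-2-ene-1-carbaldehyde
Product: 18 1β-(2,4,6-trimethoxybenzyl)eudesma-3,11-dien-6α-ol (trans-decalin; 5α-H, 7β-isopropenyl, 10β-CH3)
Conditions: Me2AlCl (2 equiv), CH2Cl2, −78 °C → −20 °C
Reagents that add atoms: none
Why: Me2AlCl binds the C6 aldehyde oxygen; C7 of the trisubstituted alkene bonds to C6 while a hydrogen of a C11 methyl group passes to oxygen through a six-centre array, so C6–C7 forms, ring B closes and the C11=C12 isopropenyl group is left. The closest known reaction is the Lewis acid type 1 carbonyl-ene cyclisation of citronellal to isopulegol. Ring B closes in the 6-exo sense with respect to C7=C11 through a chair in which C5–C6 and C10–C9 are the trans-diequatorial bonds of ring A and the C10 methyl group is axial, which gives the trans fusion already coded in 17. At C7 the isopropylidene terminus takes the equatorial position of this chair, giving 7β-isopropenyl. At C6 the complexed oxygen lies equatorial, away from the axial C10 methyl group, giving the 6α-alcohol; this centre is removed in step 13, so any 6β epimer does no harm. The step needs ene closure to outrun migration of C3=C4 into conjugation, cationic side reactions and attack on the arene. Me2AlCl scavenges protons through its Al–C bonds, the closure is intramolecular at low temperature, and the aryl ring can reach C6 only with its substituted ipso and ortho carbons.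

Step 12
Reactants: 18 1β-(2,4,6-trimethoxybenzyl)eudesma-3,11-dien-6α-ol
Product: 19 O-phenyl O-[1β-(2,4,6-trimethoxybenzyl)eudesma-3,11-dien-6α-yl] thiocarbonate
Conditions: PhOC(S)Cl, pyridine, DMAP (cat.), CH2Cl2, 20 °C
Reagents that add atoms: O-phenyl chlorothionoformate, S=C(Cl)Oc1ccccc1
Why: Acylation of the only hydroxyl group gives the radical precursor for a Barton–McCombie deoxygenation.

Step 13
Reactants: 19 O-phenyl O-[1β-(2,4,6-trimethoxybenzyl)eudesma-3,11-dien-6α-yl] thiocarbonate
Product: 20 1β-(2,4,6-trimethoxybenzyl)eudesma-3,11-diene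
Conditions: Bu3SnH (0.5 M), AIBN, toluene, 100 °C
Reagents that add atoms: none
Why: Barton–McCombie deoxygenation; the secondary C6 radical is homoallylic to both alkenes, and the high stannane concentration lets hydrogen transfer outrun the slow 3-exo closure that would start a vinyl shift. C6 becomes CH2, so both C6 epimers of 18 converge here.

Step 14
Reactants: 20 1β-(2,4,6-trimethoxybenzyl)eudesma-3,11-diene
Product: 21 3α,4α-epoxy-1β-(2,4,6-trimethoxybenzyl)eudesm-11-ene
Conditions: mCPBA (1.05 equiv), NaHCO3, CH2Cl2, −20 °C → 0 °C
Reagents that add atoms: 3-chloroperbenzoic acid, O=C(OO)c1cccc(Cl)c1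
Why: Prilezhaev epoxidation; the trisubstituted ring alkene is more electron-rich than the isopropenyl group (the limonene pattern), and the peracid comes from the α face because the axial C10 methyl group covers the β face at C4. This places the oxygen α on C4.

Step 15
Reactants: 21 3α,4α-epoxy-1β-(2,4,6-trimethoxybenzyl)eudesm-11-ene
Product: 22 1β-(2,4,6-trimethoxybenzyl)eudesm-11-en-4α-ol
Conditions: LiEt3BH, THF, 0 °C → 20 °C
Reagents that add atoms: none
Why: Hydride opening of a trisubstituted epoxide at its secondary carbon C3 (SN2) leaves the C4–O bond untouched and gives the 4α-hydroxy-4β-methyl carbinol; alkenes and aryl ethers do not react.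

Step 16
Reactants: 22 1β-(2,4,6-trimethoxybenzyl)eudesm-11-en-4α-ol; 23 2-methylpropanal
Product: 25 1β-[3-(1-hydroxy-2-methylpropyl)-2,4,6-trimethoxybenzyl]eudesm-11-en-4α-ol (both carbinol epimers), via dilithio species 24 (not isolated)
Conditions: n-BuLi (2.2 equiv), THF, 0 °C; then 23, −78 °C; buffered work-up
Reagents that add atoms: none
Why: Directed ortho-metalation: after the alkoxide forms, a ring hydrogen between two methoxy groups is removed (the two free positions are equivalent) and the aryllithium adds to the aldehyde. The new carbinol configuration is irrelevant because it is oxidised in step 18.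

Step 17
Reactants: 25 1β-[3-(1-hydroxy-2-methylpropyl)-2,4,6-trimethoxybenzyl]eudesm-11-en-4α-ol
Product: 27 3-[(4α-hydroxyeudesm-11-en-1β-yl)methyl]-5-(1-hydroxy-2-methylpropyl)-2,4,6-trimethoxybenzaldehyde, via trilithio species 26 (not isolated)
Conditions: n-BuLi (3.3 equiv), THF, 0 °C; then DMF, −78 °C → 0 °C
Reagents that add atoms: N,N-dimethylformamide, CN(C)C=O
Why: Second directed ortho-metalation at the last ring hydrogen, again flanked by two methoxy groups, with both hydroxyl groups masked as lithium alkoxides; formylation with DMF. Ring metalation at 0 °C without a diamine should be faster than allylic metalation of the isopropenyl group.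

Step 18
Reactants: 27 3-[(4α-hydroxyeudesm-11-en-1β-yl)methyl]-5-(1-hydroxy-2-methylpropyl)-2,4,6-trimethoxybenzaldehyde
Product: 28 3-[(4α-hydroxyeudesm-11-en-1β-yl)methyl]-2,4,6-trimethoxy-5-(2-methylpropanoyl)benzaldehyde
Conditions: Dess–Martin periodinane, NaHCO3, CH2Cl2, 0 °C → 20 °C
Reagents that add atoms: none
Why: Oxidation of the secondary benzylic alcohol to the aryl ketone; the tertiary alcohol cannot be oxidised, and the aldehyde and alkene are inert to the periodinane.

Step 19
Reactants: 28 3-[(4α-hydroxyeudesm-11-en-1β-yl)methyl]-2,4,6-trimethoxy-5-(2-methylpropanoyl)benzaldehyde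
Product: 29 3-[(4α-hydroxyeudesm-11-en-1β-yl)methyl]-2,4,6-trihydroxy-5-(2-methylpropanoyl)benzaldehyde (CNP0498016.1)
Conditions: NaSEt, DMF, 110 °C; then 1 M HCl, 0 °C
Reagents that add atoms: none
Why: Nucleophilic demethylation of aryl methyl ethers by thiolate (SN2 at the methyl carbon); each methoxy group is ortho to a carbonyl group that stabilises the departing phenoxide, and the basic medium spares the tertiary alcohol and the isopropenyl group that an acid would attack.

## Compound list

1 | 2-iodo-1,3,5-trimethoxybenzene | COc1cc(OC)c(I)c(OC)c1 | starting material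
2 | prop-2-en-1-ol | C=CCO | starting material
3 | 3-(2,4,6-trimethoxyphenyl)propanal | O=CCCc1c(OC)cc(OC)cc1OC | intermediate
4 | but-3-en-2-one | C=CC(C)=O | starting material
5 | (S)-5-oxo-2-(2,4,6-trimethoxybenzyl)hexanal | O=C[C@H](Cc1c(OC)cc(OC)cc1OC)CCC(C)=O | intermediate
6 | (S)-4-(2,4,6-trimethoxybenzyl)cyclohex-2-en-1-one | O=C1C=C[C@H](Cc2c(OC)cc(OC)cc2OC)CC1 | intermediate
7 | trimethyl{[(3S,4S)-3-methyl-4-(2,4,6-trimethoxybenzyl)cyclohex-1-en-1-yl]oxy}silane | C[Si](C)(C)OC1=C[C@@H](C)[C@H](Cc2c(OC)cc(OC)cc2OC)CC1 | intermediate
8 | (S)-3-methyl-4-(2,4,6-trimethoxybenzyl)cyclohex-2-en-1-one | O=C1C=C(C)[C@H](Cc2c(OC)cc(OC)cc2OC)CC1 | intermediate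
9 | 5-bromo-2-methylpent-2-ene | CC(C)=CCCBr | starting material
10 | (4-methylpent-3-en-1-yl)magnesium bromide | CC(C)=CCC[Mg]Br | intermediate
11 | trimethyl{[(3S,4S)-3-methyl-3-(4-methylpent-3-en-1-yl)-4-(2,4,6-trimethoxybenzyl)cyclohex-1-en-1-yl]oxy}silane | C[Si](C)(C)OC1=C[C@@](C)(CCC=C(C)C)[C@H](Cc2c(OC)cc(OC)cc2OC)CC1 | intermediate
12 | (2R,3S,4S)-2-(dimethoxymethyl)-3-methyl-3-(4-methylpent-3-en-1-yl)-4-(2,4,6-trimethoxybenzyl)cyclohexan-1-one (acetal cis to the chain) | COC(OC)[C@@H]1C(=O)CC[C@@H](Cc2c(OC)cc(OC)cc2OC)[C@]1(C)CCC=C(C)C | intermediate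
13 | (2S,3S,4S)-2-(dimethoxymethyl)-3-methyl-3-(4-methylpent-3-en-1-yl)-4-(2,4,6-trimethoxybenzyl)cyclohexan-1-one (acetal trans to the chain) | COC(OC)[C@H]1C(=O)CC[C@@H](Cc2c(OC)cc(OC)cc2OC)[C@]1(C)CCC=C(C)C | intermediate
14 | potassium (4S,5S,6R)-6-(dimethoxymethyl)-5-methyl-5-(4-methylpent-3-en-1-yl)-4-(2,4,6-trimethoxybenzyl)cyclohex-1-en-1-olate | COC(OC)[C@H]1C(O[K])=CC[C@@H](Cc2c(OC)cc(OC)cc2OC)[C@]1(C)CCC=C(C)C | intermediate
15 | (4S,5S,6R)-6-(dimethoxymethyl)-5-methyl-5-(4-methylpent-3-en-1-yl)-4-(2,4,6-trimethoxybenzyl)cyclohex-1-en-1-yl trifluoromethanesulfonate | COC(OC)[C@H]1C(OS(=O)(=O)C(F)(F)F)=CC[C@@H](Cc2c(OC)cc(OC)cc2OC)[C@]1(C)CCC=C(C)C | intermediate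
16 | (3S,4S,5S)-3-(dimethoxymethyl)-2,4-dimethyl-4-(4-methylpent-3-en-1-yl)-5-(2,4,6-trimethoxybenzyl)cyclohex-1-ene | COC(OC)[C@H]1C(C)=CC[C@@H](Cc2c(OC)cc(OC)cc2OC)[C@]1(C)CCC=C(C)C | intermediate
17 | (1S,5S,6S)-2,6-dimethyl-6-(4-methylpent-3-en-1-yl)-5-(2,4,6-trimethoxybenzyl)cyclohex-2-ene-1-carbaldehyde | O=C[C@H]1C(C)=CC[C@@H](Cc2c(OC)cc(OC)cc2OC)[C@]1(C)CCC=C(C)C | intermediate
18 | 1β-(2,4,6-trimethoxybenzyl)eudesma-3,11-dien-6α-ol | C=C(C)[C@@H]1CC[C@@]2(C)[C@H](Cc3c(OC)cc(OC)cc3OC)CC=C(C)[C@@H]2[C@H]1O | intermediate
19 | O-phenyl O-[1β-(2,4,6-trimethoxybenzyl)eudesma-3,11-dien-6α-yl] thiocarbonate | C=C(C)[C@@H]1CC[C@@]2(C)[C@H](Cc3c(OC)cc(OC)cc3OC)CC=C(C)[C@@H]2[C@H]1OC(=S)Oc4ccccc4 | intermediate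
20 | 1β-(2,4,6-trimethoxybenzyl)eudesma-3,11-diene | C=C(C)[C@@H]1CC[C@@]2(C)[C@H](Cc3c(OC)cc(OC)cc3OC)CC=C(C)[C@@H]2C1 | intermediate
21 | 3α,4α-epoxy-1β-(2,4,6-trimethoxybenzyl)eudesm-11-ene | C=C(C)[C@@H]1CC[C@@]2(C)[C@H](Cc3c(OC)cc(OC)cc3OC)C[C@H]4O[C@@]4(C)[C@@H]2C1 | intermediate
22 | 1β-(2,4,6-trimethoxybenzyl)eudesm-11-en-4α-ol | C=C(C)[C@@H]1CC[C@@]2(C)[C@H](Cc3c(OC)cc(OC)cc3OC)CC[C@@](C)(O)[C@@H]2C1 | intermediate
23 | 2-methylpropanal | CC(C)C=O | starting material
24 | O,C-dilithio derivative of 22 (lithium 4-alkoxide, aryllithium between two methoxy groups) | C=C(C)[C@@H]1CC[C@@]2(C)[C@H](Cc3c(OC)cc(OC)c([Li])c3OC)CC[C@@](C)(O[Li])[C@@H]2C1 | intermediate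
25 | 1β-[3-(1-hydroxy-2-methylpropyl)-2,4,6-trimethoxybenzyl]eudesm-11-en-4α-ol (both carbinol epimers) | C=C(C)[C@@H]1CC[C@@]2(C)[C@H](Cc3c(OC)cc(OC)c(C(O)C(C)C)c3OC)CC[C@@](C)(O)[C@@H]2C1 | intermediate
26 | O,O,C-trilithio derivative of 25 (two lithium alkoxides, aryllithium at the last ring position) | C=C(C)[C@@H]1CC[C@@]2(C)[C@H](Cc3c(OC)c([Li])c(OC)c(C(O[Li])C(C)C)c3OC)CC[C@@](C)(O[Li])[C@@H]2C1 | intermediate
27 | 3-[(4α-hydroxyeudesm-11-en-1β-yl)methyl]-5-(1-hydroxy-2-methylpropyl)-2,4,6-trimethoxybenzaldehyde | C=C(C)[C@@H]1CC[C@@]2(C)[C@H](Cc3c(OC)c(C=O)c(OC)c(C(O)C(C)C)c3OC)CC[C@@](C)(O)[C@@H]2C1 | intermediate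
28 | 3-[(4α-hydroxyeudesm-11-en-1β-yl)methyl]-2,4,6-trimethoxy-5-(2-methylpropanoyl)benzaldehyde | C=C(C)[C@@H]1CC[C@@]2(C)[C@H](Cc3c(OC)c(C=O)c(OC)c(C(=O)C(C)C)c3OC)CC[C@@](C)(O)[C@@H]2C1 | intermediate
29 | 3-[(4α-hydroxyeudesm-11-en-1β-yl)methyl]-2,4,6-trihydroxy-5-(2-methylpropanoyl)benzaldehyde (CNP0498016.1) | C=C(C)[C@@H]1CC[C@@]2(C)[C@H](Cc3c(O)c(C=O)c(O)c(C(=O)C(C)C)c3O)CC[C@@](C)(O)[C@@H]2C1 | target

## Step count and risks

Total step count: 19. Longest linear sequence: 19 steps (1 to 29).

**Step 11 (key step).** Most likely failure: under the Lewis acid the ring A double bond migrates into conjugation with the complexed aldehyde (which erases C5), or ring closure becomes stepwise and the C11 cation is trapped by chloride or loses the C7 proton. The cause is that 17 is a β,γ-unsaturated aldehyde with an electron-rich alkene next to the reacting centre. Fallback: close ring B while the ring A alkene is still the electron-poor enol triflate, and cross-couple afterwards. Starting from 15, the acetal is hydrolysed (aqueous oxalic acid on SiO2) to the aldehyde triflate F1, Me2AlCl closes ring B to the hydroxy decalin triflate F2, and MeMgBr with Fe(acac)3 (excess Grignard reagent for the free hydroxyl group) installs the C4 methyl group, returning to the route at 18.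

**Step 7.** Most likely failure: the dimethoxycarbenium ion also attacks the trimethoxyphenyl ring, the keto acetal loses methanol to a 2-(methoxymethylene) ketone during equilibration, or the thermodynamic margin at C5 (one extra gauche contact against one axial group) leaves part of the 5-epimer.

**Step 15.** Most likely failure: hydride has to attack C3 from the β face in a non-diaxial opening, so the reaction may be slow and Lewis acid-induced rearrangement of the epoxide to a C3 ketone may compete. Fallback: open the epoxide by electron transfer instead of nucleophilic attack. Starting from 21, lithium 4,4′-di-tert-butylbiphenylide in THF at −78 °C cleaves the C3–O bond, because the less substituted carbanion is formed, and protonation with methanol returns to the route at 22. No new compound arises.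

**Step 13.** Most likely failure: the C6 radical, homoallylic to two alkenes, rearranges by 3-exo closure and reopening, or the thionocarbonate undergoes thermal syn-elimination before it is reduced. Fallback: a polar removal of the C6 oxygen. Starting from 18, Dess–Martin periodinane gives the C6 ketone F3, p-toluenesulfonylhydrazide in ethanol at 20 °C the tosylhydrazone F4, and catecholborane followed by NaOAc trihydrate reduces F4 to the methylene compound, returning at 20. The ketone is handled without base to avoid conjugation of either β,γ-alkene.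

**Step 19.** Most likely failure: the methoxy group between the benzylic carbon and the twisted ketone is cleaved incompletely, or thiolate attacks the formyl group at the temperature needed. Fallback: chelation-directed Lewis acid dealkylation. Starting from 28, Et3SiOTf and 2,6-lutidine give the triethylsilyl ether F5, MgI2·OEt2 in toluene at 80 °C removes the three methyl groups (each ortho to a carbonyl group) to give the triphenol silyl ether F6, and Bu4NF removes the silyl group, arriving at 29.

## Further compounds

F1 | step 11 | aldehyde triflate: enol triflate 15 with the dimethoxymethyl group replaced by CHO | O=C[C@H]1C(OS(=O)(=O)C(F)(F)F)=CC[C@@H](Cc2c(OC)cc(OC)cc2OC)[C@]1(C)CCC=C(C)C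
F2 | step 11 | hydroxy decalin triflate: 6α-hydroxy-1β-(2,4,6-trimethoxybenzyl)-15-noreudesma-3,11-dien-4-yl trifluoromethanesulfonate | C=C(C)[C@@H]1CC[C@@]2(C)[C@H](Cc3c(OC)cc(OC)cc3OC)CC=C(OS(=O)(=O)C(F)(F)F)[C@@H]2[C@H]1O
F0 | step 15 | none | none
F3 | step 13 | C6 ketone: 1β-(2,4,6-trimethoxybenzyl)eudesma-3,11-dien-6-one | C=C(C)[C@@H]1CC[C@@]2(C)[C@H](Cc3c(OC)cc(OC)cc3OC)CC=C(C)[C@@H]2C1=O
F4 | step 13 | tosylhydrazone of F3 | C=C(C)[C@@H]1CC[C@@]2(C)[C@H](Cc3c(OC)cc(OC)cc3OC)CC=C(C)[C@@H]2C1=NNS(=O)(=O)c4ccc(C)cc4
F5 | step 19 | triethylsilyl ether of 28 at the C4 hydroxyl group | C=C(C)[C@@H]1CC[C@@]2(C)[C@H](Cc3c(OC)c(C=O)c(OC)c(C(=O)C(C)C)c3OC)CC[C@@](C)(O[Si](CC)(CC)CC)[C@@H]2C1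
F6 | step 19 | triphenol silyl ether: 29 with the C4 hydroxyl group as triethylsilyl ether | C=C(C)[C@@H]1CC[C@@]2(C)[C@H](Cc3c(O)c(C=O)c(O)c(C(=O)C(C)C)c3O)CC[C@@](C)(O[Si](CC)(CC)CC)[C@@H]2C1
A1 | alternative 1 | methyl 1β-{[2,4,6-tris(methoxymethoxy)phenyl]methyl}-4,10-dimethyl-3,9-dioxo-octal-4-ene-7β-carboxylate | COC(=O)[C@@H]1CC(=O)[C@@]2(C)[C@H](Cc3c(OCOC)cc(OCOC)cc3OCOC)CC(=O)C(C)=C2C1
A2 | alternative 1 | methyl 4-methyl-3,5-dioxo-4-{4-oxo-1-[2,4,6-tris(methoxymethoxy)phenyl]hexan-2-yl}cyclohexane-1-carboxylate (ester cis to the ring methyl group) | COC(=O)[C@@H]1CC(=O)[C@@](C)([C@H](Cc2c(OCOC)cc(OCOC)cc2OCOC)CC(=O)CC)C(=O)C1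
A3 | alternative 2 | deformyl target: 1-{3-[(4α-hydroxyeudesm-11-en-1β-yl)methyl]-2,4,6-trihydroxyphenyl}-2-methylpropan-1-one | C=C(C)[C@@H]1CC[C@@]2(C)[C@H](Cc3c(O)cc(O)c(C(=O)C(C)C)c3O)CC[C@@](C)(O)[C@@H]2C1
A4 | alternative 2 | methyl 2-[(4α-hydroxyeudesm-11-en-1β-yl)methyl]-8-methyl-3,5,7-trioxononanoate | C=C(C)[C@@H]1CC[C@@]2(C)[C@H](CC(C(=O)OC)C(=O)CC(=O)CC(=O)C(C)C)CC[C@@](C)(O)[C@@H]2C1
A5 | alternative 3 | trans-fused 4α-hydroxy-4β,10β-dimethyl-1-[2,4,6-tris(methoxymethoxy)benzylidene]decalin-6-one | O=C1CCC[C@@]2(C)/C(=C/c3c(OCOC)cc(OCOC)cc3OCOC)CC[C@@](C)(O)[C@H]12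
A6 | alternative 3 | 3-{5-oxo-1-[2,4,6-tris(methoxymethoxy)phenyl]hex-1-en-2-yl}cyclohex-2-en-1-one | CC(=O)CC/C(=C\c1c(OCOC)cc(OCOC)cc1OCOC)C1=CC(=O)CCC1
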